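Tuesday's flask reads 28% of homo product at 12.0 d, more than the 4% of Sunday's flask at 15.0 d, and the two runs differ in the charge of starting material while the partner stands at 0.060 M in both, so I ask what the four new flasks do to that balance.

| flask | starting material | partner | remark | time |
|---|---|---|---|---|
| Sunday's | 0.050 M | 0.060 M | run made earlier |  |
| Monday's | 0.025 M | 0.060 M | run made earlier |  |
| Tuesday's | 0.10 M | 0.060 M | run made earlier |  |
| elm | 0.050 M | 0.0600 M (in portions, 3, over 3.0 d) | first portion at the start, last at 3.0 d | 15 d |
| oak | 0.050 M (fed, over 3.0 d) | 0.0600 M | all else is in the flask from the start; the feed brings no volume worth counting | 15 d |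
| larch | 0.050 M | 0.0600 M | everything together at the start | 15 d |
| ash | 0.050 M | 0.0600 M (fed, over 3.0 d) | all else is in the flask from the start; the feed brings no volume worth counting | 15 d |

- Sunday's (time / d: target / %, homo product / %): 1.25: 40, 3; 2.08: 38, 0; 3.00: 35, 2; 5.00: 23, 4; 10.0: 3, 4; 15.0: 0, 4
- Monday's (time / d: target / %, homo product / %): 0.833: 32, 0; 2.50: 42, 1; 4.00: 33, 5; 6.00: 18, 3; 10.0: 5, 3; 12.0: 5, 3
- Tuesday's (time / d: target / %, homo product / %): 1.04: 29, 5; 1.67: 32, 8; 2.50: 29, 12; 4.00: 14, 21; 8.00: 8, 26; 12.0: 1, 28

(each reading ± 2 percentage points)

- a species is counted by the starting material in it: one homo product counts as two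

- the best flask by share of target in target plus homo product; "all alike" if 1.5 percentage points covers them all (elm / oak / larch / ash / all alike)
- share of target in target plus homo product at the end, elm
- share of target in target plus homo product at the end, oak
- share of target in target plus homo product at the end, larch
- share of target in target plus homo product at the end, ash

I order the times from short to long. Sunday's target reads 40% at 1.25 d and 35% at 3.00 d, so I take 1.25 d as the turnover time of starting material. Target's own half-life, read from Sunday's fall between 3.00 d and 10.0 d, is 1.97 d, longer than the turnover, so target rises early and then falls. The feed of 3.0 d is longer than the turnover, so in the slow flasks what has gone in by the turnover time counts, not the whole charge. The 15 d of the flask is 7.61 half-lives of target, so target ends as a small remainder and the share rests on that remainder as well as on homo product.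

If homo product takes two of what comes from starting material, and target takes one of it and one partner, then dividing the first rate by the second removes time and leaves a ratio of concentrations. So I carry the ratio of partner put in by the turnover time to starting material put in by then, the cover, which for ash is 0.500. The runs give 0.600 for Tuesday, with partner then the limiting reagent, against 1.20 for Sunday and 2.40 for Monday, whose homo readings of 4% and 3% lie within a scatter of 2 percentage points of each other. Elm has 0.400, larch 1.20 and oak 2.88, so I expect homo product near Sunday's level in oak and larch and well above it in elm and ash, whose cover is lower.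

The forecast names oak, with 12% for elm, 35% for oak, 18% for larch and 12% for ash, and holds that “nearly all target has decayed” by the end.

The flasks give oak, with 4.42% for elm, 23.2% for oak, 16.9% for larch and 4.00% for ash.

    partner + intermediate → target (k = 0.240 M⁻¹ min⁻¹)
    target → over-reaction product (k = 2.60 × 10⁻⁴ min⁻¹)
    intermediate → decomposed reagent (k = 5.50 × 10⁻⁴ min⁻¹)
    starting material → intermediate (k = 4.20 × 10⁻⁴ min⁻¹)
    partner ⇌ dormant form (K = 0.790, k = 1.60 × 10⁻⁴ min⁻¹)
    2 intermediate → homo product (k = 0.120 M⁻¹ min⁻¹)

Target's half-life in ash at 1.15 d is 1.9 d, short against the 15 d, and oak ends with 83.0% over-reaction product beside 1.45% target. Homo product follows the cover coarsely and not in order: oak at 2.88 ends with 4.81%, more than the 4.02% of larch at 1.20, ash at 0.500 ends with 18.3%, and the ash flask with 0.24 M of partner, cover 2.00, ends with 3.76%, while the ash flask with 0.015 M, cover 0.125, ends with 44.8%.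

(Readings and results come from a simulation with made-up constants, noise included.)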